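**Retrosynthetic overview**

1. Target ⇐ site-selective Steglich acylation of the naphthazarin diol with (R)-2-methylbutanoic acid ⇐ global desilylation ⇐ PhI(OAc)2 oxidation of a 5,8-disilyloxy-4-methoxy-1-naphthol.
2. Key disconnection (ring B, the only ring that is built): the naphthol ⇒ a lithiated aryl(methoxy)methyl phenyl sulfone (ring A plus the future C-4 at the acyl oxidation level) + a 2-substituted cyclopropenone that carries the whole side chain with its (R) centre. The C-3–C-4 and C-1–C-8a bonds form in one flask by conjugate addition, strain-driven ring opening to a vinylketene and 6π-electrocyclisation.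
3. Enabling feature: the cyclopropenone ring. Its CH carbon (future C-3) is the Michael terminus, and its strained C(=O)–CH bond is the one that breaks, which turns the carbonyl carbon (future C-1) into a ketene joined through C-2=C-3 to the aryl ring; the single free ortho CH of ring A (future C-8a) then closes the ring.
4. Cyclopropenone ⇐ CF2 transfer and hydrolysis on a terminal alkyne ⇐ Zn–ProPhenol asymmetric alkynylation of (E)-4-methyl-4-(triethylsilyloxy)pent-2-enal ⇐ cross-metathesis of 2-methylbut-3-en-2-ol with crotonaldehyde; sulfone ⇐ 2,5-dihydroxybenzaldehyde.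
5. Order of rings: ring A is bought; the three-membered ring is made in step 6 and consumed; ring B is formed in the key step.

Key step: step 9

Remark: 5,8-dihydroxy-1,4-naphthoquinones exchange their quinoid and benzenoid rings by fast tautomerism, so the naphthazarin made here is the target whichever tautomer is drawn; compounds 1, 2, 5, 11 and 22 (the single (R) enantiomer) are taken as commercial.

**Route**

Step 1
Reactants: 1 2-methylbut-3-en-2-ol; 2 (E)-but-2-enal (crotonaldehyde)
Product: 3 (E)-4-hydroxy-4-methylpent-2-enal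
Conditions: second-generation Hoveyda–Grubbs catalyst (2–3 mol%), excess 2, CH2Cl2, 40 °C
Reagents that add atoms: none
Why: Olefin cross-metathesis between a tertiary allylic alcohol that homodimerises slowly and an excess of the enal partner should give the (E)-enal under thermodynamic control, with loss of volatile propene driving the exchange.

Step 2
Reactants: 3 (E)-4-hydroxy-4-methylpent-2-enal
Product: 4 (E)-4-methyl-4-[(triethylsilyl)oxy]pent-2-enal
Conditions: TESOTf, 2,6-lutidine, CH2Cl2, −78 → 0 °C
Reagents that add atoms: triethylsilyl trifluoromethanesulfonate, CC[Si](CC)(CC)OS(=O)(=O)C(F)(F)F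
Why: Silyl triflate/2,6-lutidine silylation is the standard way to cap a hindered tertiary alcohol, and the enal has no enolisable γ-hydrogen to divert the reagent.

Step 3
Reactants: 4 (E)-4-methyl-4-[(triethylsilyl)oxy]pent-2-enal; 5 ethynyltrimethylsilane
Product: 6 (3R,4E)-6-methyl-6-[(triethylsilyl)oxy]-1-(trimethylsilyl)hept-4-en-1-yn-3-ol
Conditions: (S,S)-ProPhenol (10 mol%), Me2Zn, Ph3P=O (20 mol%), toluene, 0–4 °C
Reagents that add atoms: none
Why: Zn–ProPhenol-catalysed asymmetric alkynylation of an α,β-unsaturated aldehyde (Trost alkynylation), in which the dinuclear zinc catalyst binds aldehyde and zinc acetylide and should deliver the alkynyl group to the Si face of the formyl group to set the (R) carbinol centre; the sense of induction is to be confirmed by Mosher ester analysis and the antipodal ligand taken if it proves opposite.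

Step 4
Reactants: 6 (3R,4E)-6-methyl-6-[(triethylsilyl)oxy]-1-(trimethylsilyl)hept-4-en-1-yn-3-ol
Product: 7 (3R,4E)-3-[(tert-butyldimethylsilyl)oxy]-6-methyl-6-[(triethylsilyl)oxy]-1-(trimethylsilyl)hept-4-en-1-yne
Conditions: TBSCl, imidazole, DMF, 20 °C
Reagents that add atoms: tert-butyldimethylsilyl chloride, CC(C)(C)[Si](C)(C)Cl
Why: Standard imidazole-promoted silylation of a secondary alcohol, which does not touch the carbinol centre.

Step 5
Reactants: 7 (3R,4E)-3-[(tert-butyldimethylsilyl)oxy]-6-methyl-6-[(triethylsilyl)oxy]-1-(trimethylsilyl)hept-4-en-1-yne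
Product: 8 (3R,4E)-3-[(tert-butyldimethylsilyl)oxy]-6-methyl-6-[(triethylsilyl)oxy]hept-4-en-1-yne
Conditions: K2CO3 (cat.), MeOH, 0 → 20 °C
Reagents that add atoms: none
Why: Methanolysis of the C(sp)–SiMe3 bond under mild base is selective over the two O-silyl ethers and gives the terminal alkyne needed for carbene transfer.

Step 6
Reactants: 8 (3R,4E)-3-[(tert-butyldimethylsilyl)oxy]-6-methyl-6-[(triethylsilyl)oxy]hept-4-en-1-yne
Product: 10 2-{(1R,2E)-1-[(tert-butyldimethylsilyl)oxy]-4-methyl-4-[(triethylsilyl)oxy]pent-2-en-1-yl}cycloprop-2-en-1-one, via gem-difluorocyclopropene 9 (not isolated)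
Conditions: TMSCF3, NaI, THF, 65 °C (sealed tube); then wet silica gel, CH2Cl2, 20 °C
Reagents that add atoms: (trifluoromethyl)trimethylsilane, C[Si](C)(C)C(F)(F)F; water, O
Why: [2+1] cycloaddition of difluorocarbene (from TMSCF3/NaI) to a terminal alkyne followed by hydrolysis of the gem-difluorocyclopropene is the standard entry to monosubstituted cyclopropenones, and the unhindered alkyne should outcompete the 1,2-disubstituted alkene, which is flanked by a quaternary carbon and two inductively withdrawing silyloxy-bearing carbons.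

Step 7
Reactants: 11 2,5-dihydroxybenzaldehyde
Product: 12 2,5-bis[(tert-butyldimethylsilyl)oxy]benzaldehyde
Conditions: TBSCl, imidazole, DMF, 20 °C
Reagents that add atoms: tert-butyldimethylsilyl chloride, CC(C)(C)[Si](C)(C)Cl
Why: Standard bis-silylation of the two phenols; aryl TBS ethers should tolerate the mild acid and the organolithium conditions ahead and are removed with fluoride at the end.

Step 8
Reactants: 12 2,5-bis[(tert-butyldimethylsilyl)oxy]benzaldehyde
Product: 14 {2,5-bis[(tert-butyldimethylsilyl)oxy]phenyl}(methoxy)methyl phenyl sulfone (racemic), via dimethyl acetal 13 (not isolated)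
Conditions: HC(OMe)3, MeOH, PPTS (cat.), 20 °C; evaporate; PhSO2H, CH2Cl2, 4 Å MS, 20 °C
Reagents that add atoms: trimethyl orthoformate, COC(OC)OC; benzenesulfinic acid, OS(=O)c1ccccc1
Why: Acid-catalysed acetalisation followed by exchange of one methoxy group for sulfinate through the aryl-stabilised oxocarbenium ion (S-alkylation of the sulfinate) is the usual preparation of α-alkoxy sulfones; the new carbon centre is racemic and is planarised in the next step.

Step 9
Reactants: 14 {2,5-bis[(tert-butyldimethylsilyl)oxy]phenyl}(methoxy)methyl phenyl sulfone; 10 2-{(1R,2E)-1-[(tert-butyldimethylsilyl)oxy]-4-methyl-4-[(triethylsilyl)oxy]pent-2-en-1-yl}cycloprop-2-en-1-one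
Product: 19 5,8-bis[(tert-butyldimethylsilyl)oxy]-2-{(1R,2E)-1-[(tert-butyldimethylsilyl)oxy]-4-methyl-4-[(triethylsilyl)oxy]pent-2-en-1-yl}-4-methoxynaphthalen-1-ol, via lithiated sulfone 15 (not isolated), via cyclopropanone enolate adduct 16 (not isolated), via aryl(methoxy)vinylketene 17 (not isolated), via 4-aryl-4-methoxycyclobutenone 18 (not isolated)
Conditions: n-BuLi (1.0 equiv), THF, −78 °C; solution added to 10 in THF, −78 → 20 °C; then toluene, 100 °C
Reagents that add atoms: none
Why: Proposed new method: lithiated α-methoxy sulfone 15, an aryl(methoxy)carbene equivalent, should add in conjugate fashion to the unsubstituted ring CH of cyclopropenone 10 to give cyclopropanone enolate 16, and release of the three-ring strain then drives a Grob-type fragmentation (enolate oxygen pushes, the ring C(=O)–CH bond breaks, sulfinate leaves) to aryl(methoxy)vinylketene 17, the intermediate common to the Dötz benzannulation and the Moore rearrangement. The closest known reaction types are the conjugate addition/ring opening of cyclopropenones by phosphines and by leaving-group-bearing stabilised ylides (which give 2-pyranones through the analogous vinylketene), the use of lithiated α-methoxy sulfones as carbenoids that lose sulfinate in one-carbon ring expansions, and the thermal Moore rearrangement of 4-aryl-4-alkoxycyclobutenones; their merger into a benzannulation of a cyclopropenone is what is new. Ring B is closed by thermal 6π-electrocyclisation of 17 (ketene carbon onto the aryl ortho carbon, disrotatory) and aromatising proton shift to the naphthol, so that the CH–C(OMe) bond and the C(OH)–aryl bond are made in one flask. No stereocentre is created, since the two transient sp3 centres of 16 become sp2, and the silyloxy-bearing (R) centre is never deprotonated or ionised and is carried through unchanged. The step needs attack at the CH rather than the substituted ring carbon (secured by sterics), the aryl group cis to the ketene (secured because ketene of the wrong geometry can only close to cyclobutenone 18, which re-opens on heating with methoxy rotating outward and aryl inward) and closure at one aryl position (secured because the other ortho position carries OTBS). Direct 1,2-addition to the carbonyl would not divert the sequence either, because semipinacol shift with loss of sulfinate leads to the same cyclobutenone 18.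

Step 10
Reactants: 19 5,8-bis[(tert-butyldimethylsilyl)oxy]-2-{(1R,2E)-1-[(tert-butyldimethylsilyl)oxy]-4-methyl-4-[(triethylsilyl)oxy]pent-2-en-1-yl}-4-methoxynaphthalen-1-ol
Product: 20 5,8-bis[(tert-butyldimethylsilyl)oxy]-2-{(1R,2E)-1-[(tert-butyldimethylsilyl)oxy]-4-methyl-4-[(triethylsilyl)oxy]pent-2-en-1-yl}naphthalene-1,4-dione
Conditions: PhI(OAc)2, MeCN/H2O, 0 °C
Reagents that add atoms: water, O
Why: Oxidative demethylation of a 4-methoxy-1-naphthol to the 1,4-naphthoquinone with PhI(OAc)2 in aqueous acetonitrile proceeds through the quinone monoketal, and the free 1-OH left by the annulation directs the oxidation to this ring so that the silylated ring stays benzenoid.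

Step 11
Reactants: 20 5,8-bis[(tert-butyldimethylsilyl)oxy]-2-{(1R,2E)-1-[(tert-butyldimethylsilyl)oxy]-4-methyl-4-[(triethylsilyl)oxy]pent-2-en-1-yl}naphthalene-1,4-dione
Product: 21 2-[(1R,2E)-1,4-dihydroxy-4-methylpent-2-en-1-yl]-5,8-dihydroxynaphthalene-1,4-dione
Conditions: HF·pyridine, pyridine, THF, 0 → 20 °C
Reagents that add atoms: none
Why: Buffered HF·pyridine should cleave the two peri aryl silyl ethers, the secondary TBS ether and the tertiary TES ether in one operation (fluoride desilylation) without the strong acid or base that would ionise the doubly allylic system, releasing the naphthazarin.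

Step 12
Reactants: 21 2-[(1R,2E)-1,4-dihydroxy-4-methylpent-2-en-1-yl]-5,8-dihydroxynaphthalene-1,4-dione; 22 (R)-2-methylbutanoic acid
Product: 23 (1R,2E)-1-(5,8-dihydroxy-1,4-dioxo-1,4-dihydronaphthalen-2-yl)-4-hydroxy-4-methylpent-2-en-1-yl (2R)-2-methylbutanoate (CNP0265539.1)
Conditions: DCC, DMAP (cat.), CH2Cl2, 0 → 20 °C
Reagents that add atoms: none
Why: Steglich esterification should acylate the secondary allylic alcohol selectively, as in the acylation of shikonin, because the tertiary alcohol is too hindered and the peri phenols are locked in hydrogen bonds to the quinone carbonyls; neither stereocentre is touched under cold carbodiimide activation.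

**Compound list**

1 | 2-methylbut-3-en-2-ol | C=CC(C)(C)O | starting material
2 | (E)-but-2-enal | C/C=C/C=O | starting material
3 | (E)-4-hydroxy-4-methylpent-2-enal | O=C/C=C/C(C)(C)O | intermediate
4 | (E)-4-methyl-4-[(triethylsilyl)oxy]pent-2-enal | O=C/C=C/C(C)(C)O[Si](CC)(CC)CC | intermediate
5 | ethynyltrimethylsilane | C#C[Si](C)(C)C | starting material
6 | (3R,4E)-6-methyl-6-[(triethylsilyl)oxy]-1-(trimethylsilyl)hept-4-en-1-yn-3-ol | O[C@H](/C=C/C(C)(C)O[Si](CC)(CC)CC)C#C[Si](C)(C)C | intermediate
7 | (3R,4E)-3-[(tert-butyldimethylsilyl)oxy]-6-methyl-6-[(triethylsilyl)oxy]-1-(trimethylsilyl)hept-4-en-1-yne | CC(C)(C)[Si](C)(C)O[C@H](/C=C/C(C)(C)O[Si](CC)(CC)CC)C#C[Si](C)(C)C | intermediate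
8 | (3R,4E)-3-[(tert-butyldimethylsilyl)oxy]-6-methyl-6-[(triethylsilyl)oxy]hept-4-en-1-yne | CC(C)(C)[Si](C)(C)O[C@H](/C=C/C(C)(C)O[Si](CC)(CC)CC)C#C | intermediate
9 | 1-{(1R,2E)-1-[(tert-butyldimethylsilyl)oxy]-4-methyl-4-[(triethylsilyl)oxy]pent-2-en-1-yl}-3,3-difluorocycloprop-1-ene | CC(C)(C)[Si](C)(C)O[C@H](/C=C/C(C)(C)O[Si](CC)(CC)CC)C1=CC1(F)F | intermediate
10 | 2-{(1R,2E)-1-[(tert-butyldimethylsilyl)oxy]-4-methyl-4-[(triethylsilyl)oxy]pent-2-en-1-yl}cycloprop-2-en-1-one | CC(C)(C)[Si](C)(C)O[C@H](/C=C/C(C)(C)O[Si](CC)(CC)CC)C1=CC1=O | intermediate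
11 | 2,5-dihydroxybenzaldehyde | O=Cc1cc(O)ccc1O | starting material
12 | 2,5-bis[(tert-butyldimethylsilyl)oxy]benzaldehyde | O=Cc1cc(O[Si](C)(C)C(C)(C)C)ccc1O[Si](C)(C)C(C)(C)C | intermediate
13 | 2,5-bis[(tert-butyldimethylsilyl)oxy]benzaldehyde dimethyl acetal | COC(OC)c1cc(O[Si](C)(C)C(C)(C)C)ccc1O[Si](C)(C)C(C)(C)C | intermediate
14 | {2,5-bis[(tert-butyldimethylsilyl)oxy]phenyl}(methoxy)methyl phenyl sulfone (racemic) | COC(c1cc(O[Si](C)(C)C(C)(C)C)ccc1O[Si](C)(C)C(C)(C)C)S(=O)(=O)c1ccccc1 | intermediate
15 | α-lithio derivative of sulfone 14 | COC([Li])(c1cc(O[Si](C)(C)C(C)(C)C)ccc1O[Si](C)(C)C(C)(C)C)S(=O)(=O)c1ccccc1 | intermediate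
16 | lithium cyclopropanone enolate from addition of 15 to the ring CH of 10 (mixture of diastereomers at the two new centres) | CC(C)(C)[Si](C)(C)O[C@H](/C=C/C(C)(C)O[Si](CC)(CC)CC)C1=C(O[Li])C1C(OC)(c1cc(O[Si](C)(C)C(C)(C)C)ccc1O[Si](C)(C)C(C)(C)C)S(=O)(=O)c1ccccc1 | intermediate
17 | 4-{2,5-bis[(tert-butyldimethylsilyl)oxy]phenyl}-4-methoxy-2-[(1R,2E)-disilyloxyalkenyl]buta-1,3-dien-1-one (vinylketene, either enol ether geometry) | CC(C)(C)[Si](C)(C)O[C@H](/C=C/C(C)(C)O[Si](CC)(CC)CC)C(=C=O)C=C(OC)c1cc(O[Si](C)(C)C(C)(C)C)ccc1O[Si](C)(C)C(C)(C)C | intermediate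
18 | 4-{2,5-bis[(tert-butyldimethylsilyl)oxy]phenyl}-4-methoxy-2-[(1R,2E)-disilyloxyalkenyl]cyclobut-2-en-1-one | CC(C)(C)[Si](C)(C)O[C@H](/C=C/C(C)(C)O[Si](CC)(CC)CC)C1=CC(OC)(c2cc(O[Si](C)(C)C(C)(C)C)ccc2O[Si](C)(C)C(C)(C)C)C1=O | intermediate
19 | 5,8-bis[(tert-butyldimethylsilyl)oxy]-2-{(1R,2E)-1-[(tert-butyldimethylsilyl)oxy]-4-methyl-4-[(triethylsilyl)oxy]pent-2-en-1-yl}-4-methoxynaphthalen-1-ol | CC(C)(C)[Si](C)(C)O[C@H](/C=C/C(C)(C)O[Si](CC)(CC)CC)c1cc(OC)c2c(O[Si](C)(C)C(C)(C)C)ccc(O[Si](C)(C)C(C)(C)C)c2c1O | intermediate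
20 | 5,8-bis[(tert-butyldimethylsilyl)oxy]-2-{(1R,2E)-1-[(tert-butyldimethylsilyl)oxy]-4-methyl-4-[(triethylsilyl)oxy]pent-2-en-1-yl}naphthalene-1,4-dione | CC(C)(C)[Si](C)(C)O[C@H](/C=C/C(C)(C)O[Si](CC)(CC)CC)C1=CC(=O)c2c(O[Si](C)(C)C(C)(C)C)ccc(O[Si](C)(C)C(C)(C)C)c2C1=O | intermediate
21 | 2-[(1R,2E)-1,4-dihydroxy-4-methylpent-2-en-1-yl]-5,8-dihydroxynaphthalene-1,4-dione | O[C@H](/C=C/C(C)(C)O)C1=CC(=O)c2c(O)ccc(O)c2C1=O | intermediate
22 | (R)-2-methylbutanoic acid | CC[C@@H](C)C(=O)O | starting material
23 | (1R,2E)-1-(5,8-dihydroxy-1,4-dioxo-1,4-dihydronaphthalen-2-yl)-4-hydroxy-4-methylpent-2-en-1-yl (2R)-2-methylbutanoate | CC[C@@H](C)C(=O)O[C@H](/C=C/C(C)(C)O)C1=CC(=O)c2c(O)ccc(O)c2C1=O | target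

**Step count and risks**

Total steps: 12. Longest linear sequence: 10 steps (steps 1–6, then 9–12).

Steps most likely to fail:

1. Step 9 (key step, proposed new method). Proton transfer from the acidic ring C–H of the cyclopropenone to the carbanion, or capture of the ketene by a second carbanion, may outrun the addition/fragmentation/electrocyclisation sequence; inverse addition is meant to limit both. If addition occurred at the substituted ring carbon instead, the isomeric naphthol would still give quinone 20 in step 10, because the 5,8-bis(silyloxy)naphthoquinone core is symmetric. Fallback (known chemistry, Dötz benzannulation): it sets out from alkyne 8, bypasses cyclopropenone 10 and comes back at naphthol 19. Commercial 2-bromobenzene-1,4-diol is bis-silylated (TBSCl, imidazole) to 2-bromo-1,4-bis[(tert-butyldimethylsilyl)oxy]benzene F1. Bromine–lithium exchange (n-BuLi, Et2O, −78 °C, kept cold to forestall oxygen-to-carbon silyl migration), addition to Cr(CO)6 and O-methylation of the acyl chromate with MeOTf should give pentacarbonyl{[2,5-bis(tert-butyldimethylsilyloxy)phenyl](methoxy)methylidene}chromium F2. Heating F2 with 8 (THF, 55 °C) and demetalation in air should give 19, with the regiochemistry normal for terminal alkynes (substituent next to the phenol).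

2. Step 6. Difluorocarbene may also cyclopropanate the side-chain alkene, and the monosubstituted cyclopropenone may be lost during hydrolysis or chromatography. Fallback (cyclopropenone acetal route, no carbene in the presence of the alkene): it sets out from enal 4 and comes back at cyclopropenone 10. 1,3-Dichloroacetone and 2,2-dimethylpropane-1,3-diol (TsOH, toluene, Dean–Stark) give 2,2-bis(chloromethyl)-5,5-dimethyl-1,3-dioxane F3, and NaNH2 in liquid NH3 closes it to 6,6-dimethyl-4,8-dioxaspiro[2.5]oct-1-ene F4. Lithiation of F4 (n-BuLi, THF, −78 °C) and addition to 4 should give racemic (E)-1-(6,6-dimethyl-4,8-dioxaspiro[2.5]oct-1-en-1-yl)-4-methyl-4-[(triethylsilyl)oxy]pent-2-en-1-ol F5. Lipase-catalysed kinetic resolution (Pseudomonas cepacia lipase, vinyl acetate, MTBE) is expected from Kazlauskas' rule to acylate the (R) enantiomer, giving the (R)-acetate F6; methanolysis (K2CO3, MeOH) gives the (R)-alcohol F7 (if the enzyme preference is opposite, the unreacted alcohol is F7). Silylation (TBSCl, imidazole) gives the (R)-TBS ether F8, and mild acetal hydrolysis (Amberlyst-15, wet acetone, 20 °C) should release 10.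

3. Step 8. The electron-rich α-methoxy sulfone may ionise back to the oxocarbenium ion with loss of sulfinate during isolation, or the sulfinic acid may strip an aryl silyl ether. Fallback (sulfide oxidation instead of sulfinate exchange): it sets out from acetal 13 and comes back at sulfone 14. Exchange of one methoxy group with thiophenol (BF3·OEt2 cat., CH2Cl2, −78 °C) should give the O,S-acetal {2,5-bis[(tert-butyldimethylsilyl)oxy]phenyl}(methoxy)methyl phenyl sulfide F9, and oxidation at sulfur (mCPBA, NaHCO3, CH2Cl2, 0 °C) then gives 14 under non-acidic conditions.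

**Further compounds**

F1 | step 9 | 2-bromo-1,4-bis[(tert-butyldimethylsilyl)oxy]benzene | Brc1cc(O[Si](C)(C)C(C)(C)C)ccc1O[Si](C)(C)C(C)(C)C
F2 | step 9 | pentacarbonyl{[2,5-bis(tert-butyldimethylsilyloxy)phenyl](methoxy)methylidene}chromium | COC(c1cc(O[Si](C)(C)C(C)(C)C)ccc1O[Si](C)(C)C(C)(C)C)=[Cr](=C=O)(=C=O)(=C=O)(=C=O)=C=O
F3 | step 6 | 2,2-bis(chloromethyl)-5,5-dimethyl-1,3-dioxane | ClCC1(CCl)OCC(C)(C)CO1
F4 | step 6 | 6,6-dimethyl-4,8-dioxaspiro[2.5]oct-1-ene | CC1(C)COC2(C=C2)OC1
F5 | step 6 | racemic (E)-1-(6,6-dimethyl-4,8-dioxaspiro[2.5]oct-1-en-1-yl)-4-methyl-4-[(triethylsilyl)oxy]pent-2-en-1-ol | OC(/C=C/C(C)(C)O[Si](CC)(CC)CC)C1=CC12OCC(C)(C)CO2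
F6 | step 6 | (1R,2E)-1-(6,6-dimethyl-4,8-dioxaspiro[2.5]oct-1-en-1-yl)-4-methyl-4-[(triethylsilyl)oxy]pent-2-en-1-yl acetate | CC(=O)O[C@H](/C=C/C(C)(C)O[Si](CC)(CC)CC)C1=CC12OCC(C)(C)CO2
F7 | step 6 | (1R,2E)-1-(6,6-dimethyl-4,8-dioxaspiro[2.5]oct-1-en-1-yl)-4-methyl-4-[(triethylsilyl)oxy]pent-2-en-1-ol | O[C@H](/C=C/C(C)(C)O[Si](CC)(CC)CC)C1=CC12OCC(C)(C)CO2
F8 | step 6 | tert-butyldimethylsilyl ether of F7 | CC(C)(C)[Si](C)(C)O[C@H](/C=C/C(C)(C)O[Si](CC)(CC)CC)C1=CC12OCC(C)(C)CO2
F9 | step 8 | {2,5-bis[(tert-butyldimethylsilyl)oxy]phenyl}(methoxy)methyl phenyl sulfide | COC(Sc1ccccc1)c1cc(O[Si](C)(C)C(C)(C)C)ccc1O[Si](C)(C)C(C)(C)C
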